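**Retrosynthetic overview**
- GA66 (the target) ⇐ 15-oxo-GA25 by hydride delivery to the exo face; the enone ⇐ GA25 by SeO2 allylic oxidation (ene, then [2,3] shift) and alcohol oxidation.
- GA25 ⇐ its 1-ene ⇐ oxidative cleavage of the C-19–C-20 bond of a bridged cyclopentanone, which releases the 19- and 20-acids together.
- Key disconnection: C-10–C-20, made by a Claisen [3,3] rearrangement of the exocyclic enol ether derived from a 19,2α-lactone with a 1(10)-double bond; this sets the C-10 quaternary centre.
- That lactone ⇐ gibberellic acid (GA3) by base-induced allylic lactone transposition, then radical removal of 3-OH and 13-OH.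
- Rings A to D are bought intact in GA3; the only ring formed is the bridged C-4/C-19/C-20/C-10/C-5 cyclopentanone (step 4), opened again in step 5.

Assumption: α/β are used as in gibberellin drawings (H-5 and H-9 are β; C-19 and C-20 are α), GA25 and GA66 are the usual short names of gibberell-16-ene-7,19,20-trioic acid and of its 15β-hydroxy derivative (the target), and gibberellic acid, a bulk fermentation product, is the single chiral starting material.

**Step 1**
Reactants: 1 gibberellic acid (GA3)
Product: 3 isogibberellic acid (iso-GA3), via 2β,3β-epoxy diacid 2 (not isolated)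
Conditions: NaOH (0.05 M in H2O, 3 equiv), 20 °C, 2 h; then 1 M HCl to pH 2.5, EtOAc
Reagents that add atoms: none
Why: The ionised 3β-hydroxyl opens the strained allylic 19,10-lactone by an anti SN2′ displacement to epoxide 2, and the freed C-19 carboxylate reopens it at allylic C-2 from the α face, so this allylic lactone transposition puts the lactone oxygen on C-2 cis to C-19, restores the 3β-OH and touches no other stereocentre.

**Step 2**
Reactants: 3 isogibberellic acid
Product: 4 isogibberellic acid 3,13-bis(methyl oxalate)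
Conditions: ClCOCO2Me (6 equiv), pyridine, DMAP (0.3 equiv), CH2Cl2, 0 → 25 °C; pH 5 phosphate buffer work-up
Reagents that add atoms: methyl chlorooxalate, COC(=O)C(=O)Cl
Why: DMAP-catalysed acylation converts the secondary 3-OH and the bridgehead tertiary 13-OH into radical-labile methyl oxalate esters, the CO2H is free again after aqueous work-up, and no stereocentre changes.

**Step 3**
Reactants: 4 isogibberellic acid 3,13-bis(methyl oxalate)
Product: 5 3,13-dideoxyisogibberellic acid
Conditions: Bu3SnH (5 equiv), AIBN (0.3 equiv, in portions), PhMe, 110 °C; aq. KF work-up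
Reagents that add atoms: none
Why: Barton-type radical deoxygenation of methyl oxalate esters replaces both C–O bonds by C–H (C-3 becomes CH2, and the cage fixes the configuration of bridgehead C-13), while the lactone, the acid and both alkenes are inert to tin radicals.

**Step 4**
Reactants: 5 3,13-dideoxyisogibberellic acid
Product: 7 19-oxo-19,20-cyclogibberella-1,16-dien-7-oic acid, via exocyclic enol ether 6 (not isolated)
Conditions: Cp2TiMe2 (3 equiv; one equivalent is spent deprotonating the CO2H), PhMe–THF, 75 °C, dark, 24 h until the reagent is consumed; then 150 °C (sealed tube), 4 h; aq. citric acid work-up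
Reagents that add atoms: dimethyltitanocene (Petasis reagent) Cp2TiMe2, [CH3-].[CH3-].[Ti+4].c1cc[cH-]c1.c1cc[cH-]c1
Why: Petasis methylenation turns the lactone carbonyl into allyl vinyl ether 6, and a Claisen [3,3]-sigmatropic rearrangement through the enforced boat transition state then forms the C-10–C-20 bond on the α face, because the migrating CH2 is tethered to C-4α and the departing oxygen sits on C-2α, which sets the C-10 quaternary centre cis to C-19.

**Step 5**
Reactants: 7 19-oxo-19,20-cyclogibberella-1,16-dien-7-oic acid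
Product: 9 gibberella-1,16-diene-7,19,20-trioic acid (1,2-didehydro-GA25), via 19,20-diketone 8 (not isolated)
Conditions: KOt-Bu (6 equiv), O2 (1 atm), t-BuOH–THF, 25 °C; then 30% aq. H2O2, 0 → 25 °C; 1 M HCl
Reagents that add atoms: dioxygen, O=O; hydrogen peroxide, OO
Why: Enolate autoxidation at C-20, the only enolisable position, gives the non-enolisable α-diketone 8, which alkaline H2O2 cleaves (Baeyer–Villiger-type oxidative cleavage) to the 19,20-diacid without touching a stereocentre, C-6 being protected as the α-carbon of a carboxylate.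

**Step 6**
Reactants: 9 gibberella-1,16-diene-7,19,20-trioic acid
Product: 10 GA25 (gibberell-16-ene-7,19,20-trioic acid)
Conditions: [Rh(nbd)(dppb)]BF4 (5 mol %), H2 (1 atm), CH2Cl2–MeOH, 25 °C, stopped after 1.0 equiv H2
Reagents that add atoms: none
Why: In this carboxyl-directed homogeneous hydrogenation the cationic rhodium catalyst is held by the C-20 and C-19 acids flanking the ring A alkene, so the 1,2-double bond is saturated faster than the undirected exocyclic 16-ene, and no stereocentre is formed.

**Step 7**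
Reactants: 10 GA25
Product: 12 15-oxo-GA25, via 15α-hydroxy-GA25 11 (not isolated)
Conditions: SeO2 (0.5 equiv), t-BuOOH (3 equiv), CH2Cl2–1,4-dioxane, 25 °C; then Dess–Martin periodinane (3 equiv), 25 °C
Reagents that add atoms: selenium dioxide, O=[Se]=O; tert-butyl hydroperoxide, CC(C)(C)OO
Why: SeO2 allylic oxidation (ene reaction followed by a [2,3]-sigmatropic shift) forms the C-15–O bond on the exposed exo (α) face and restores the 16-ene, C-15 being the only usable allylic position because C-13 is a bridgehead, and Dess–Martin oxidation in the same flask converts the alcohol into the exocyclic enone.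

**Step 8**
Reactants: 12 15-oxo-GA25
Product: 13 GA66 (15β-hydroxy-GA25)
Conditions: NaBH4 (5 equiv), CeCl3·7H2O (1.5 equiv), MeOH, −40 → 0 °C; aq. citric acid
Reagents that add atoms: none
Why: In this Luche 1,2-reduction hydride attacks the C-15 carbonyl from the exo (α) face of the bicyclo[3.2.1]octane, away from the C-9/C-11 bridge, giving the endo 15β-alcohol under substrate control, while CeCl3 suppresses conjugate reduction of the methylene ketone.

**Compound list**
1 | gibberellic acid (GA3): 3β,13-dihydroxy-20-norgibberella-1,16-diene-7,19-dioic acid 19,10α-lactone | C=C1[C@]2(O)CC[C@H]3[C@]45C=C[C@H](O)[C@@](C)(C(=O)O5)[C@H]4[C@H](C(=O)O)[C@]3(C2)C1 | starting material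
2 | 2β,3β-epoxy-13-hydroxy-20-norgibberella-1(10),16-diene-7,19-dioic acid | C=C1[C@]2(O)CC[C@H]3C4=C[C@@H]5O[C@@H]5[C@@](C)(C(=O)O)[C@H]4[C@H](C(=O)O)[C@]3(C2)C1 | intermediate
3 | isogibberellic acid: 3β,13-dihydroxy-20-norgibberella-1(10),16-diene-7,19-dioic acid 19,2α-lactone | C=C1[C@]2(O)CC[C@H]3C4=C[C@@H]5[C@H](O)[C@@](C)(C(=O)O5)[C@H]4[C@H](C(=O)O)[C@]3(C2)C1 | intermediate
4 | isogibberellic acid 3,13-bis(methyl oxalate) | C=C1[C@]2(OC(=O)C(=O)OC)CC[C@H]3C4=C[C@@H]5[C@H](OC(=O)C(=O)OC)[C@@](C)(C(=O)O5)[C@H]4[C@H](C(=O)O)[C@]3(C2)C1 | intermediate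
5 | 3,13-dideoxyisogibberellic acid: 20-norgibberella-1(10),16-diene-7,19-dioic acid 19,2α-lactone | C=C1[C@@H]2CC[C@H]3C4=C[C@@H]5C[C@@](C)(C(=O)O5)[C@H]4[C@H](C(=O)O)[C@]3(C2)C1 | intermediate
6 | 2α,19-epoxy-19-methylidene-20-norgibberella-1(10),16-dien-7-oic acid (lactone C=O of 5 replaced by C=CH2) | C=C1[C@@H]2CC[C@H]3C4=C[C@@H]5C[C@@](C)(C(=C)O5)[C@H]4[C@H](C(=O)O)[C@]3(C2)C1 | intermediate
7 | 19-oxo-19,20-cyclogibberella-1,16-dien-7-oic acid (C-4–CO–CH2–C-10 bridge on the α face) | C=C1[C@@H]2CC[C@H]3[C@]4(C5)C=CC[C@@](C)(C5=O)[C@H]4[C@H](C(=O)O)[C@]3(C2)C1 | intermediate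
8 | 19,20-dioxo-19,20-cyclogibberella-1,16-dien-7-oic acid | C=C1[C@@H]2CC[C@H]3[C@]4(C5=O)C=CC[C@@](C)(C5=O)[C@H]4[C@H](C(=O)O)[C@]3(C2)C1 | intermediate
9 | gibberella-1,16-diene-7,19,20-trioic acid (1,2-didehydro-GA25) | C=C1[C@@H]2CC[C@H]3[C@]4(C(=O)O)C=CC[C@@](C)(C(=O)O)[C@H]4[C@H](C(=O)O)[C@]3(C2)C1 | intermediate
10 | GA25 (gibberell-16-ene-7,19,20-trioic acid) | C=C1[C@@H]2CC[C@H]3[C@]4(C(=O)O)CCC[C@@](C)(C(=O)O)[C@H]4[C@H](C(=O)O)[C@]3(C2)C1 | intermediate
11 | 15α-hydroxy-GA25 (exo alcohol) | C=C1[C@@H]2CC[C@H]3[C@]4(C(=O)O)CCC[C@@](C)(C(=O)O)[C@H]4[C@H](C(=O)O)[C@]3(C2)[C@H]1O | intermediate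
12 | 15-oxo-GA25 (15-oxogibberell-16-ene-7,19,20-trioic acid) | C=C1[C@@H]2CC[C@H]3[C@]4(C(=O)O)CCC[C@@](C)(C(=O)O)[C@H]4[C@H](C(=O)O)[C@]3(C2)C1=O | intermediate
13 | GA66 (15β-hydroxy-GA25; 15β-hydroxygibberell-16-ene-7,19,20-trioic acid, endo alcohol) | C=C1[C@@H]2CC[C@H]3[C@]4(C(=O)O)CCC[C@@](C)(C(=O)O)[C@H]4[C@H](C(=O)O)[C@]3(C2)[C@@H]1O | target

**Totals**
Total step count: 8. Longest linear sequence: 8 steps (fully linear from gibberellic acid).

**Steps most likely to fail, with fallbacks**

Step 4 (methylenation of a hindered lactone beside a free acid, then a Claisen in a bridged system; excess reagent could also methylenate ketone 7). The fallback brings in C-20 by a [2,3]-sigmatropic rearrangement instead. It sets out from 5: the lactone is saponified (LiOH, aq. THF) and the dicarboxylate methylated in the same flask (MeI, DMF) to dimethyl 2α-hydroxy-20-norgibberella-1(10),16-diene-7,19-dioate F1. Heating F1 with Me2NCH(OMe)2 in xylene at 150 °C (Büchi [2,3]-sigmatropic rearrangement) moves a CONMe2 group suprafacially from O-2α to C-10α, giving gibberella-1,16-diene-7,19,20-trioic acid 7,19-dimethyl ester 20-(N,N-dimethylamide) F2. LiSPr in HMPA removes both methyl groups; the freed 19-acid, 1,3-diaxial to the amide, then expels dimethylamine in warm dilute aqueous HCl through gibberella-1,16-diene-7,19,20-trioic acid 19,20-anhydride F3, which aqueous LiOH opens. Acidification rejoins the route at 9.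

Step 5 (one-flask autoxidation and cleavage on a polyfunctional acid). The fallback replaces the radical-chain autoxidation by stepwise ionic oxidation. It sets out from 7: the enolate (KN(SiMe3)2, 2.2 equiv, THF, −78 °C) is hydroxylated with MoO5·py·HMPA to 20-hydroxy-19-oxo-19,20-cyclogibberella-1,16-dien-7-oic acid F4 (exo alcohol; its configuration is lost in the next operation). Dess–Martin periodinane then gives the diketone as an isolated compound, rejoining the route at 8, which is cleaved with alkaline H2O2 as in the second half of step 5.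

Step 6 (the 16-ene may be reduced or isomerised alongside the ring A alkene). The fallback gives up chemoselectivity and rebuilds the exocyclic alkene afterwards. It sets out from 9: SeO2/t-BuOOH then Dess–Martin periodinane, as in step 7, passes through 15α-hydroxygibberella-1,16-diene-7,19,20-trioic acid F5 to 15-oxogibberella-1,16-diene-7,19,20-trioic acid F6 (the 1,1-disubstituted 16-ene reacts with SeO2 before the cis-disubstituted ring A alkene). H2 over 10% Pd/C in EtOAc–MeOH then saturates both C=C bonds to 15-oxo-16,17-dihydro-GA25 F7 (16-methyl endo; either C-16 epimer serves). IBX in DMSO at 75 °C dehydrogenates this ketone; the only other β-hydrogen is on bridgehead C-13, so the new double bond can only be the exocyclic 16(17)-ene. This rejoins the route at 12.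

**Further compounds**
F1 | step 4 | dimethyl 2α-hydroxy-20-norgibberella-1(10),16-diene-7,19-dioate | C=C1[C@@H]2CC[C@H]3C4=C[C@@H](O)C[C@@](C)(C(=O)OC)[C@H]4[C@H](C(=O)OC)[C@]3(C2)C1
F2 | step 4 | gibberella-1,16-diene-7,19,20-trioic acid 7,19-dimethyl ester 20-(N,N-dimethylamide) | C=C1[C@@H]2CC[C@H]3[C@]4(C(=O)N(C)C)C=CC[C@@](C)(C(=O)OC)[C@H]4[C@H](C(=O)OC)[C@]3(C2)C1
F3 | step 4 | gibberella-1,16-diene-7,19,20-trioic acid 19,20-anhydride | C=C1[C@@H]2CC[C@H]3[C@]4(C5=O)C=CC[C@@](C)(C(=O)O5)[C@H]4[C@H](C(=O)O)[C@]3(C2)C1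
F4 | step 5 | 20-hydroxy-19-oxo-19,20-cyclogibberella-1,16-dien-7-oic acid (exo alcohol) | C=C1[C@@H]2CC[C@H]3[C@]4([C@H]5O)C=CC[C@@](C)(C5=O)[C@H]4[C@H](C(=O)O)[C@]3(C2)C1
F5 | step 6 | 15α-hydroxygibberella-1,16-diene-7,19,20-trioic acid | C=C1[C@@H]2CC[C@H]3[C@]4(C(=O)O)C=CC[C@@](C)(C(=O)O)[C@H]4[C@H](C(=O)O)[C@]3(C2)[C@H]1O
F6 | step 6 | 15-oxogibberella-1,16-diene-7,19,20-trioic acid | C=C1[C@@H]2CC[C@H]3[C@]4(C(=O)O)C=CC[C@@](C)(C(=O)O)[C@H]4[C@H](C(=O)O)[C@]3(C2)C1=O
F7 | step 6 | 15-oxo-16,17-dihydro-GA25 (16-methyl endo) | C[C@@H]1[C@@H]2CC[C@H]3[C@]4(C(=O)O)CCC[C@@](C)(C(=O)O)[C@H]4[C@H](C(=O)O)[C@]3(C2)C1=O
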